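The time of reading is 50 h: at that hour the two flasks epsilon and beta are compared.

all flasks: left-handed substrate 0.050 M; right-handed substrate 0.050 M; precatalyst 25 µM
- green: reagent 0.085 M (fed, over 2.5 h); run made earlier; the fed solution adds 0.25 times the starting volume
- violet: reagent 0.088 M (fed, over 2.5 h); run made earlier; the fed solution adds 0.25 times the starting volume
- teal: reagent 0.087 M (fed, over 2.5 h); run made earlier; the fed solution adds 0.25 times the starting volume
- epsilon: reagent 0.0750 M (fed, over 2.5 h); the fed solution adds 0.25 times the starting volume; time 50 h
- beta: reagent 0.120 M (fed, over 2.5 h); the fed solution adds 0.25 times the starting volume; time 50 h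

| run | time / h | left-handed product / % | right-handed product / % | left-handed substrate / % |
|---|---|---|---|---|
| green | 2.00 | 8.1 | 3.6 | 41.4 |
| green | 6.00 | 29.8 | 11.1 | 20.9 |
| green | 12.0 | 39.8 | 21.3 | 9.5 |
| green | 20.0 | 43.7 | 26.7 | 6.0 |
| green | 25.0 | 46.9 | 28.9 | 4.6 |
| violet | 2.00 | 7.9 | 3.4 | 43.5 |
| violet | 4.00 | 22.2 | 9.5 | 29.1 |
| violet | 8.00 | 35.5 | 16.2 | 16.1 |
| violet | 12.0 | 39.8 | 21.5 | 9.7 |
| violet | 25.0 | 47.7 | 30.3 | 3.8 |
| teal | 2.00 | 8.1 | 3.1 | 43.4 |
| teal | 6.00 | 30.1 | 10.7 | 20.5 |
| teal | 12.0 | 42.2 | 22.2 | 10.0 |
| teal | 20.0 | 45.2 | 27.9 | 5.2 |
| teal | 25.0 | 48.1 | 30.3 | 3.7 |

(each reading ± 1 percentage point)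

- free catalyst is single-handed; left-handed substrate and right-handed substrate are mirror images of each other, charged as a racemate, each of them at the stated concentration
- amounts are per litre of the starting volume; all of the dose is in the solution fed
- an excess is the difference of the two amounts in percent of their sum
- an excess is below zero if the other one leads

- the flask that ends with the higher excess of left-handed product over right-handed product in the product, or "neither" when 2 percentage points or less lies between them (epsilon / beta / neither)
- excess of left-handed product over right-handed product in the product at the end, epsilon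
- excess of left-handed product over right-handed product in the product at the end, beta

1. Follow one substrate molecule: at each moment it is taken or it waits. At 12.0 h the green, violet and teal runs keep on average 19.5 % of the left-handed charge and, by difference, 56.0 % of the right-handed charge. The ratio of their logarithms reads 2.82. This is the selectivity factor: the odds of a left-handed molecule being taken over a right-handed one at equal amounts. With the factor held constant, if x is the right-handed share left, the left-handed share left is x raised to that factor.

2. First rung: the feed ends at 2.5 h. In the teal run the left-handed substrate shows a half-life of about 4.72 h, read between 2.00 h and 12.0 h, longer than the feed.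

3. Next rung: multiplying by the factor gives the right-handed half-life in teal, about 13.3 h, still shorter than the reading time.

4. Last rung, epsilon: taking one reagent per product, its charge covers 75.0 % of both substrates, so reagent is the limiting reagent. Once that charge is used, the two shares left in epsilon sum to 0.500. One Newton step from 0.5 gives x = 42.1 % and a left-handed share of 8.72 %, so this reckoning puts the excess at 22.4 %.

5. Last rung, beta: its charge covers 120 % of both substrates, so this reckoning for beta runs up to the reading time. Using the right-handed half-life from the teal run, crudely, x is 7.42 % and the excess 3.82 %.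

The forecast names epsilon, with 23 % for epsilon and 4.5 % for beta, slightly above this reckoning on both: “Pushing a kinetic resolution to completion erases the excess.”

The simulation gives epsilon, with 24.3 % for epsilon and 2.12 % for beta.

    reagent + catalyst intermediate A → free catalyst + left-handed product (k = 5.15 M⁻¹ s⁻¹)
    precatalyst → free catalyst (k = 3.58 × 10⁻⁴ s⁻¹)
    free catalyst + left-handed substrate ⇌ catalyst intermediate A (K = 25.0 M⁻¹, k = 1400 M⁻¹ s⁻¹)
    reagent + catalyst intermediate B → free catalyst + right-handed product (k = 1.94 M⁻¹ s⁻¹)
    free catalyst + right-handed substrate ⇌ catalyst intermediate B (K = 22.0 M⁻¹, k = 827 M⁻¹ s⁻¹)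

At 50 h neither flask has fully come to rest. Epsilon then keeps 1.9 % of its reagent, and its excess stands at 23.3 % after 500 h. Epsilon's right-handed share 44 %, raised to the factor, gives 10.0 %; the simulated left-handed share is 8.6 %. The catalyst charge, which holds whatever substrate sits in catalyst intermediate A and catalyst intermediate B, is 0.0500 % of the left-handed charge, and the dosing of reagent over time makes no difference to epsilon's excess. Beta keeps 18 % of its reagent and 4.2 % of its right-handed substrate at 50 h, and its excess stands at 0 % after 500 h.

A neighbour of beta with 0.030 M of reagent has shares summing to 1.40; one Newton step from 0.7 gives x = 83.5 %, a left-handed share of 60.2 % and an excess of 41.4 %. At 50 h the simulation leaves that neighbour 83 % of its right-handed substrate and 57 % of its left-handed substrate, with an excess of 43.3 %.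

The runs come from a simulation for an exercise; noise was put on by code.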